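## Retrosynthetic overview

1. Numbering: C1 = carbinol carbon carrying the butenoyl group (C2 = its C=O), C5 = CH–O-isovalerate, C6 = lactone CH–O, C7 = lactone CH, C8 = CH2, C9 = CHOH, C10 = CH–CH3, C11 = lactone α-carbon (C12 = lactone C=O, C13 = exocyclic CH2). Feature: in the cycloheptane ring C1 and C7 are 1,4-related across C5–C6 and tied on the other side by C10–C9(O)–C8. The ring is therefore a 2,5-disubstituted furan (C1, C5, C6, C7, the C1 oxygen, arms C2 and C11) plus a three-carbon oxyallyl unit (C8–C10), and this core has a hidden mirror plane.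
2. Key disconnection: C7–C8 and C1–C10, by (4+3) cycloaddition of 2,5-bis[(4-methoxybenzyloxy)methyl]furan with the oxyallyl cation from 1,1,3,3-tetrabromoacetone. The seven-membered carbocycle and its oxygen bridge form first, as a meso 8-oxabicyclo[3.2.1]octenone.
3. The symmetry is broken by chiral lithium amide deprotonation and methylation (C10). Exo dihydroxylation oxygenates C5 and C6. The C7–O bridge bond is then cut by β-elimination from the C9 ketone, leaving the oxygen on C1, and C9 and C7 are set by hydroxyl-directed reduction and hydrogenation.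
4. Second ring: the C11 arm becomes an ethynyl group (adds C13), and Pd-catalysed cyclocarbonylation onto C6–OH closes the α-methylene-γ-lactone (adds C12).
5. End game: C5 is inverted by oxidation and C1-hydroxyl-directed reduction (C5 is neopentyl-like, so SN2 inversion is not relied on) and esterified. The C2 arm is oxidised, (Z)-propenylated and oxidised to the enone.

Key step: step 2

Convention: α is the face of the seven-membered ring that carries the C1 oxygen (the former furan oxygen), β the other face. The target has C1–OH, C6–O, C11 (on C7) and the C10 methyl α, and C5–O, C9–OH and C2 β.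

Assumption: the (R,R) amide base is taken to select the CH2 that becomes C10; if the sense of induction is the opposite one, the (S,S) base is used and nothing else changes.

## Route

Step 1
Reactants: 1 2,5-bis(hydroxymethyl)furan; 2 4-methoxybenzyl chloride
Product: 3 2,5-bis[(4-methoxybenzyloxy)methyl]furan
Conditions: NaH, Bu4NI (cat.), DMF, 0 °C → rt
Reagents that add atoms: 4-methoxybenzyl chloride (compound 2), COc1ccc(CCl)cc1
Why: Williamson ether synthesis on both primary furfuryl alkoxides; 4-methoxybenzyl ethers are used so that the two arms can later be told apart by oxidation next to the freed C1 hydroxyl.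

Step 2
Reactants: 3 2,5-bis[(4-methoxybenzyloxy)methyl]furan; 4 1,1,3,3-tetrabromoacetone
Product: 7 meso-1,5-bis[(4-methoxybenzyloxy)methyl]-8-oxabicyclo[3.2.1]oct-6-en-3-one, via bromozinc dibromo-oxyallyl cation 5 (not isolated), via dibromo cycloadduct 6 (not isolated)
Conditions: Zn dust, B(OEt)3, THF, 0 °C → rt; then Zn–Cu couple, NH4Cl, MeOH, rt
Reagents that add atoms: 1,1,3,3-tetrabromoacetone (compound 4), O=C(C(Br)Br)C(Br)Br
Why: Zinc takes two bromides from 4 to give the bromozinc oxyallyl cation 5, whose three-carbon 2π unit adds across the two α-carbons of the furan 4π system (concerted, or stepwise through a furan-stabilised cation that closes at once), forming C7–C8 and C1–C10; the Zn–Cu couple then replaces both C–Br bonds of 6 by C–H. The closest known reaction type is the (4+3) cycloaddition of furans with oxyallyl cations generated from polybromoketones and zinc, followed by reductive debromination. Both rings close in the one intermolecular annulation: the seven-membered carbocycle by joining the two termini of the allyl cation to C1 and C7, and with it the tetrahydropyranone ring in which the furan oxygen becomes the one-atom bridge. The two new bridgehead stereocentres C1 and C7 are controlled by geometry alone, since an oxygen bridge can only span cis positions, so 7 is meso and the two CHBr centres of 6 are erased in the debromination. No regio- or facial selectivity is needed because both partners are symmetric; what is needed is cycloaddition in preference to electrophilic substitution of the furan, and the 2,5-disubstitution blocks both α-positions against substitution. The two alkyl-type arms also make the furan an electron-rich, reactive diene of the 2,5-dialkylfuran class.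

Step 3
Reactants: 7 meso ketone
Product: 9 2-methyl-1,5-bis[(4-methoxybenzyloxy)methyl]-8-oxabicyclo[3.2.1]oct-6-en-3-one with the C10 methyl axial and α, via lithium enolate 8 (not isolated)
Conditions: (R,R)-[PhCH(Me)]2NLi (from the amine and n-BuLi), LiCl, THF, −78 °C; then MeI, −78 → −40 °C
Reagents that add atoms: iodomethane, CI
Why: Enantiotopic deprotonation of the meso ketone by the C2-symmetric chiral lithium amide (asymmetric desymmetrisation) gives enolate 8, which is methylated on its exo face, anti to the C5=C6 bridge, so the C10 methyl is axial, α and cis to the bridge oxygen, and this one event fixes the absolute configuration of the whole series.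

Step 4
Reactants: 9 C10-methyl ketone
Product: 10 exo-cis-diol (C5–OH and C6–OH both α)
Conditions: OsO4 (2 mol %), NMO, acetone/H2O, rt
Reagents that add atoms: N-methylmorpholine N-oxide, C[N+]1([O-])CCOCC1; water, O
Why: Upjohn dihydroxylation: OsO4 reaches C5=C6 only from the exo face (the side of the one-atom oxygen bridge, the other face being covered by the C8–C9–C10 bridge), so both hydroxyls should come out α, cis to the bridge oxygen, and the near-neutral medium should leave the axial C10 methyl in place.

Step 5
Reactants: 10 exo-cis-diol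
Product: 11 C5,C6-O-isopropylidene ketone
Conditions: 2,2-dimethoxypropane, PPTS (cat.), acetone, rt
Reagents that add atoms: 2,2-dimethoxypropane, COC(C)(C)OC
Why: Acid-catalysed transketalisation gives the five-membered acetonide of the cis-diol, which protects both hydroxyls through the base and Lewis acid steps and later shields the α face of C7=C8.

Step 6
Reactants: 11 acetonide ketone
Product: 12 trimethylsilyl enol ether (C8=C9)
Conditions: LiN(i-Pr)2 (commercial solution), Me3SiCl (internal quench), THF, −78 °C
Reagents that add atoms: chlorotrimethylsilane, C[Si](C)(C)Cl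
Why: Kinetic enolisation takes the axial hydrogen of the C8 methylene and not the lone equatorial hydrogen on C10, which is badly aligned with the carbonyl π system, and in situ trapping as the silyl enol ether fixes the C8=C9 regiochemistry and keeps C10 intact.

Step 7
Reactants: 12 silyl enol ether
Product: 14 ring-opened enone (C9=O and C7=C8) with free C1–OH and the C5/C6 acetonide, via C1-O-trimethylsilyl enone 13 (not isolated)
Conditions: Me3SiOTf (0.1 equiv), 2,6-di-tert-butylpyridine (0.2 equiv), CH2Cl2, −78 → −30 °C; then aqueous citric acid, THF, 0 °C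
Reagents that add atoms: none
Why: Lewis-acid-triggered β-elimination (retro-oxa-Michael opening of an 8-oxabicyclo[3.2.1]octan-3-one silyl enol ether): silylation of the bridge oxygen lets the tertiary, allylic C7–O bond ionise with the push of the enol ether to give enone 13 with the oxygen left on C1, and the labile tertiary silyl ether is then hydrolysed by mild acid rather than base, which avoids retro-aldol cleavage of the β-hydroxy ketone.

Step 8
Reactants: 14 hydroxy enone
Product: 15 allylic alcohol with C9–OH β (1,3-anti to C1–OH)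
Conditions: Me4NBH(OAc)3, MeCN/AcOH, −30 °C
Reagents that add atoms: none
Why: Saksena–Evans reduction: the C1 hydroxyl exchanges onto boron and delivers hydride intramolecularly to the α face of the C9 carbonyl in a 1,2-sense, so the new C9 hydroxyl should be β and anti to the C1 hydroxyl.

Step 9
Reactants: 15 allylic alcohol
Product: 16 cycloheptane diol with C7–H β and the C11 arm α
Conditions: [Ir(cod)(PCy3)(py)]PF6 (5 mol %), H2 (1 atm), CH2Cl2, 0 °C → rt
Reagents that add atoms: none
Why: Hydroxyl-directed homogeneous hydrogenation with the Crabtree catalyst: the allylic C9–OH binds iridium and hydrogen is delivered to the β face of the trisubstituted C7=C8 bond, the face also left open by the α-acetonide, so C7–H should be β and the C11 arm α (cis to C6–O), and the benzylic ethers are not hydrogenolysed.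

Step 10
Reactants: 16 diol
Product: 17 C9 tert-butyldimethylsilyl ether
Conditions: TBSCl, imidazole, DMF, rt
Reagents that add atoms: tert-butyldimethylsilyl chloride, CC(C)(C)[Si](C)(C)Cl
Why: Standard silylation of the secondary C9 hydroxyl; the tertiary C1 hydroxyl does not react and stays free for the next step.

Step 11
Reactants: 17 C9 silyl ether
Product: 18 C1,C2-O-(4-methoxybenzylidene) acetal with free C11–OH (acetal carbon as a mixture of epimers)
Conditions: DDQ (2.5 equiv), 4 Å molecular sieves, CH2Cl2, 0 °C → rt; then aqueous NaHCO3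
Reagents that add atoms: none
Why: DDQ oxidises both 4-methoxybenzyl ethers to oxocarbenium ions: the one on C2 is captured by the adjacent C1 hydroxyl as the five-membered benzylidene acetal (oxidative acetal formation), while the one on C11 has no hydroxyl within reach and is hydrolysed on work-up, so the two arms become different.

Step 12
Reactants: 18 primary alcohol
Product: 19 C11 aldehyde
Conditions: Dess–Martin periodinane, NaHCO3, CH2Cl2, 0 °C → rt
Reagents that add atoms: none
Why: Dess–Martin oxidation of the only free hydroxyl to the aldehyde under buffered conditions that should not epimerise C7.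

Step 13
Reactants: 19 aldehyde
Product: 20 C7-ethynyl compound (C11≡C13)
Conditions: dimethyl (1-diazo-2-oxopropyl)phosphonate, K2CO3, MeOH, 0 °C → rt
Reagents that add atoms: dimethyl (1-diazo-2-oxopropyl)phosphonate, COP(=O)(OC)C(=[N+]=[N-])C(C)=O
Why: Seyferth–Gilbert homologation with the Ohira–Bestmann reagent converts the aldehyde into the terminal alkyne, adding C13, under carbonate/methanol conditions mild enough that the C7 centre should be kept.

Step 14
Reactants: 20 alkyne
Product: 21 tetraol (C1, C2, C5 and C6 hydroxyls free, C9–OTBS kept)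
Conditions: CSA (cat.), MeOH, 0 °C → rt
Reagents that add atoms: none
Why: Acid-catalysed acetal exchange with methanol removes the isopropylidene and the 4-methoxybenzylidene acetals together, while the hindered secondary silyl ether on C9 is the slowest group to cleave under these conditions.

Step 15
Reactants: 21 tetraol alkyne
Product: 22 cis-fused α-methylene-γ-lactone triol (C1, C2 and C5 hydroxyls free)
Conditions: PdCl2 (5 mol %), SnCl2 (5 mol %), PPh3 (10 mol %), CO (7 atm), MeCN, 75 °C
Reagents that add atoms: carbon monoxide, [C-]#[O+]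
Why: Palladium-catalysed cyclocarbonylation of a homopropargylic alcohol: the alkoxycarbonyl–palladium species formed at C6–OH adds syn across the alkyne in a 5-exo-dig sense and protonolysis gives the α-methylene-γ-lactone, cis-fused because C6–O and C7–C11 are both α, and no other hydroxyl can reach the alkyne through a five-membered ring.

Step 16
Reactants: 22 triol
Product: 23 C2 tert-butyldimethylsilyl ether
Conditions: TBSCl (1.1 equiv), imidazole, CH2Cl2/DMF, 0 °C
Reagents that add atoms: tert-butyldimethylsilyl chloride, CC(C)(C)[Si](C)(C)Cl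
Why: Selective silylation of the primary C2 hydroxyl over the hindered secondary C5 and tertiary C1 hydroxyls, so that C2 can neither be oxidised nor direct hydride in the next two steps.

Step 17
Reactants: 23 diol
Product: 24 C5 ketone
Conditions: IBX, DMSO, rt
Reagents that add atoms: none
Why: IBX oxidises the secondary alcohol of a secondary/tertiary 1,2-diol to the α-hydroxy ketone without C–C cleavage and leaves tert-butyldimethylsilyl ethers and the methylene lactone alone.

Step 18
Reactants: 24 α-hydroxy ketone
Product: 25 C5 β-alcohol (trans to C1–OH and to C6–O)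
Conditions: Me4NBH(OAc)3, MeCN/AcOH, −20 → 0 °C
Reagents that add atoms: none
Why: Hydroxyl-directed triacetoxyborohydride reduction (Saksena–Evans type): the α-oriented C1 hydroxyl, the only free hydroxyl, binds boron and delivers hydride to the α face of the C5 ketone, which should give the β alcohol, i.e. the inversion of the centre made in step 4 that an SN2 reaction at this neopentyl-like carbon could not be trusted to give.

Step 19
Reactants: 25 C5 β-alcohol
Product: 26 C5 isovalerate
Conditions: isovaleric anhydride, DMAP, Et3N, CH2Cl2, rt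
Reagents that add atoms: 3-methylbutanoic anhydride, CC(C)CC(=O)OC(=O)CC(C)C
Why: DMAP-catalysed acylation of the secondary C5 alcohol; the tertiary C1 hydroxyl is not acylated under these conditions.

Step 20
Reactants: 26 bis-silyl ether
Product: 27 primary C2 alcohol (C9–OTBS kept)
Conditions: HF·pyridine, pyridine, THF, 0 °C
Reagents that add atoms: none
Why: Buffered HF·pyridine cleaves the primary silyl ether much faster than the hindered secondary one on C9 and does not touch the esters.

Step 21
Reactants: 27 primary alcohol
Product: 28 C2 aldehyde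
Conditions: IBX, DMSO, rt
Reagents that add atoms: none
Why: IBX oxidation of the primary alcohol next to the tertiary carbinol gives the α-hydroxy aldehyde without glycol cleavage, and the aldehyde has no α-hydrogen to lose.

Step 22
Reactants: 28 aldehyde
Product: 29 (Z)-allylic alcohol at C2 (both C2 epimers)
Conditions: (Z)-1-bromopropene, t-BuLi (2 equiv), Et2O, −78 °C; CeCl3, THF, −78 °C; then 28, −78 °C; AcOH quench at −78 °C
Reagents that add atoms: (Z)-1-bromopropene, C/C=C\Br
Why: Bromine–lithium exchange on (Z)-1-bromopropene proceeds with retention of the double-bond geometry, and the weakly basic organocerium reagent made from it should add 1,2 to the aldehyde much faster than to the lactone or ester at −78 °C; the new C2 carbinol centre is not controlled and is removed in the next step.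

Step 23
Reactants: 29 allylic alcohol
Product: 30 (Z)-enone with C9–OTBS
Conditions: IBX, DMSO, rt, dark
Reagents that add atoms: none
Why: IBX oxidation of the allylic alcohol to the enone under neutral conditions at room temperature, which should neither isomerise the cis double bond nor cleave the α-ketol.

Step 24
Reactants: 30 silyl ether
Product: 31 target CNP0186412.2
Conditions: HF·pyridine, THF, 0 °C → rt
Reagents that add atoms: none
Why: Fluoride-mediated removal of the last silyl ether under mildly acidic conditions that should spare the (Z)-enone, the methylene lactone and the isovalerate.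

## Compound list

1 | 2,5-bis(hydroxymethyl)furan | OCc1ccc(CO)o1 | starting material
2 | 4-methoxybenzyl chloride | COc1ccc(CCl)cc1 | starting material
3 | 2,5-bis[(4-methoxybenzyloxy)methyl]furan | COc1ccc(COCc2ccc(COCc3ccc(OC)cc3)o2)cc1 | intermediate
4 | 1,1,3,3-tetrabromoacetone | O=C(C(Br)Br)C(Br)Br | starting material
5 | bromozinc 1,3-dibromo-2-oxyallyl cation (bromide) | Br[CH+]C(=CBr)O[Zn]Br.[Br-] | intermediate (not isolated)
6 | 2,4-dibromo-1,5-bis[(4-methoxybenzyloxy)methyl]-8-oxabicyclo[3.2.1]oct-6-en-3-one (C–Br epimers) | O=C1C(Br)[C@]2(COCc3ccc(OC)cc3)C=C[C@@](COCc3ccc(OC)cc3)(O2)C1Br | intermediate (not isolated)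
7 | meso-1,5-bis[(4-methoxybenzyloxy)methyl]-8-oxabicyclo[3.2.1]oct-6-en-3-one | O=C1C[C@]2(COCc3ccc(OC)cc3)C=C[C@@](COCc3ccc(OC)cc3)(O2)C1 | intermediate
8 | lithium enolate of 7 (C9–OLi, C9=C10) | [Li]OC1=C[C@@]2(COCc3ccc(OC)cc3)C=C[C@@](COCc3ccc(OC)cc3)(C1)O2 | intermediate (not isolated)
9 | C10-methyl ketone, methyl axial and cis to the oxygen bridge | O=C1C[C@]2(COCc3ccc(OC)cc3)C=C[C@@](COCc3ccc(OC)cc3)(O2)[C@H]1C | intermediate
10 | exo-cis-C5,C6-diol of 9 | O=C1C[C@]2(COCc3ccc(OC)cc3)[C@@H](O)[C@@H](O)[C@@](COCc3ccc(OC)cc3)(O2)[C@H]1C | intermediate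
11 | C5,C6-O-isopropylidene derivative of 10 | O=C1C[C@]2(COCc3ccc(OC)cc3)[C@H]4OC(C)(C)O[C@H]4[C@@](COCc3ccc(OC)cc3)(O2)[C@H]1C | intermediate
12 | C8=C9 trimethylsilyl enol ether of 11 | C[Si](C)(C)OC1=C[C@]2(COCc3ccc(OC)cc3)[C@H]4OC(C)(C)O[C@H]4[C@@](COCc3ccc(OC)cc3)(O2)[C@H]1C | intermediate
13 | ring-opened C7=C8 enone, C1–OSiMe3 | CC1(C)O[C@@H]2C(COCc3ccc(OC)cc3)=CC(=O)[C@H](C)[C@@](O[Si](C)(C)C)(COCc3ccc(OC)cc3)[C@@H]2O1 | intermediate (not isolated)
14 | ring-opened C7=C8 enone, C1–OH free | CC1(C)O[C@@H]2C(COCc3ccc(OC)cc3)=CC(=O)[C@H](C)[C@@](O)(COCc3ccc(OC)cc3)[C@@H]2O1 | intermediate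
15 | allylic alcohol, C9–OH β | CC1(C)O[C@@H]2C(COCc3ccc(OC)cc3)=C[C@@H](O)[C@H](C)[C@@](O)(COCc3ccc(OC)cc3)[C@@H]2O1 | intermediate
16 | saturated diol, C7–H β, C11 arm α | CC1(C)O[C@@H]2[C@H](COCc3ccc(OC)cc3)C[C@@H](O)[C@H](C)[C@@](O)(COCc3ccc(OC)cc3)[C@@H]2O1 | intermediate
17 | C9–OTBS ether of 16 | CC1(C)O[C@@H]2[C@H](COCc3ccc(OC)cc3)C[C@@H](O[Si](C)(C)C(C)(C)C)[C@H](C)[C@@](O)(COCc3ccc(OC)cc3)[C@@H]2O1 | intermediate
18 | C1,C2-O-(4-methoxybenzylidene) acetal, C11–OH free | CC1(C)O[C@@H]2[C@H](CO)C[C@@H](O[Si](C)(C)C(C)(C)C)[C@H](C)[C@@]3(COC(c4ccc(OC)cc4)O3)[C@@H]2O1 | intermediate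
19 | C11 aldehyde | CC1(C)O[C@@H]2[C@H](C=O)C[C@@H](O[Si](C)(C)C(C)(C)C)[C@H](C)[C@@]3(COC(c4ccc(OC)cc4)O3)[C@@H]2O1 | intermediate
20 | C7-ethynyl compound | CC1(C)O[C@@H]2[C@H](C#C)C[C@@H](O[Si](C)(C)C(C)(C)C)[C@H](C)[C@@]3(COC(c4ccc(OC)cc4)O3)[C@@H]2O1 | intermediate
21 | tetraol alkyne, C9–OTBS | O[C@@H]1[C@H](C#C)C[C@@H](O[Si](C)(C)C(C)(C)C)[C@H](C)[C@@](O)(CO)[C@@H]1O | intermediate
22 | cis-fused α-methylene-γ-lactone triol | C=C1C(=O)O[C@@H]2[C@H]1C[C@@H](O[Si](C)(C)C(C)(C)C)[C@H](C)[C@@](O)(CO)[C@@H]2O | intermediate
23 | C2–OTBS ether of 22 | C=C1C(=O)O[C@@H]2[C@H]1C[C@@H](O[Si](C)(C)C(C)(C)C)[C@H](C)[C@@](O)(CO[Si](C)(C)C(C)(C)C)[C@@H]2O | intermediate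
24 | C5 ketone | C=C1C(=O)O[C@@H]2[C@H]1C[C@@H](O[Si](C)(C)C(C)(C)C)[C@H](C)[C@@](O)(CO[Si](C)(C)C(C)(C)C)C2=O | intermediate
25 | C5 β-alcohol | C=C1C(=O)O[C@@H]2[C@H]1C[C@@H](O[Si](C)(C)C(C)(C)C)[C@H](C)[C@@](O)(CO[Si](C)(C)C(C)(C)C)[C@H]2O | intermediate
26 | C5 isovalerate | C=C1C(=O)O[C@@H]2[C@H]1C[C@@H](O[Si](C)(C)C(C)(C)C)[C@H](C)[C@@](O)(CO[Si](C)(C)C(C)(C)C)[C@H]2OC(=O)CC(C)C | intermediate
27 | primary C2 alcohol | C=C1C(=O)O[C@@H]2[C@H]1C[C@@H](O[Si](C)(C)C(C)(C)C)[C@H](C)[C@@](O)(CO)[C@H]2OC(=O)CC(C)C | intermediate
28 | C2 aldehyde | C=C1C(=O)O[C@@H]2[C@H]1C[C@@H](O[Si](C)(C)C(C)(C)C)[C@H](C)[C@@](O)(C=O)[C@H]2OC(=O)CC(C)C | intermediate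
29 | (Z)-allylic alcohol at C2 (C2 epimers) | C=C1C(=O)O[C@@H]2[C@H]1C[C@@H](O[Si](C)(C)C(C)(C)C)[C@H](C)[C@@](O)(C(O)/C=C\C)[C@H]2OC(=O)CC(C)C | intermediate
30 | (Z)-enone, C9–OTBS | C=C1C(=O)O[C@@H]2[C@H]1C[C@@H](O[Si](C)(C)C(C)(C)C)[C@H](C)[C@@](O)(C(=O)/C=C\C)[C@H]2OC(=O)CC(C)C | intermediate
31 | CNP0186412.2 | C=C1C(=O)O[C@@H]2[C@H]1C[C@@H](O)[C@H](C)[C@@](O)(C(=O)/C=C\C)[C@H]2OC(=O)CC(C)C | target

Total step count: 24. Longest linear sequence: 24 steps (1 → 31).

## Steps most likely to fail

1. Step 18. Hydride may not be delivered from the C1 hydroxyl, because the five-membered delivery geometry of an α-hydroxy ketone is less favourable than the six-membered one, and external attack on the β face would return the C5 epimer of step 4. Fallback, by substitution instead of reduction: starting from 23, the C5 hydroxyl is converted with Tf2O/pyridine (CH2Cl2, −20 °C) into the C5 α-triflate F1. This is displaced with Bu4NNO2 (toluene, rt; Lattrell–Dax inversion) to give the C5 β-nitrite ester F2, which is hydrolysed on aqueous work-up to 25, where the route is rejoined.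

2. Step 22. The organometallic reagent may lose chemoselectivity (attack on the lactone or ester, conjugate addition to the methylene lactone, alkoxide-triggered acyl shift from C5–O to C2–O), or the propenyl geometry may erode. Fallback, by alkynylation and semi-hydrogenation: starting from 28, zinc-mediated addition of propyne (Zn(OTf)2, Et3N, toluene, rt) gives the propargylic alcohol F3. Semi-hydrogenation over Pd/CaCO3 poisoned with Pb(OAc)2 and quinoline (Lindlar catalyst), stopped at one equivalent of H2, gives 29, where the route is rejoined.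

3. Step 13. The α-branched, β-alkoxy aldehyde may epimerise at C7 or lose the C6 oxygen by β-elimination under the basic homologation conditions. Fallback, by a vinyl triflate and carbonylative lactonisation: starting from 19, MeMgBr (THF, −78 °C) gives the secondary alcohol F4, and Dess–Martin oxidation gives the methyl ketone F5. Kinetic enolisation at the methyl group with KN(SiMe3)2 and trapping with PhNTf2 (THF, −78 °C) gives the enol triflate F6. CSA/MeOH removes both acetals to give the tetraol triflate F7, and Pd(PPh3)4, CO (1 atm), Et3N (MeCN, 60 °C) closes the α-methylene lactone to give 22, where the route is rejoined.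

## Further compounds

F1 | step 18 | C5 α-triflate of 23 | C=C1C(=O)O[C@@H]2[C@H]1C[C@@H](O[Si](C)(C)C(C)(C)C)[C@H](C)[C@@](O)(CO[Si](C)(C)C(C)(C)C)[C@@H]2OS(=O)(=O)C(F)(F)F
F2 | step 18 | C5 β-nitrite ester | C=C1C(=O)O[C@@H]2[C@H]1C[C@@H](O[Si](C)(C)C(C)(C)C)[C@H](C)[C@@](O)(CO[Si](C)(C)C(C)(C)C)[C@H]2ON=O
F3 | step 22 | C2 propargylic alcohol (C2 epimers) | C=C1C(=O)O[C@@H]2[C@H]1C[C@@H](O[Si](C)(C)C(C)(C)C)[C@H](C)[C@@](O)(C(O)C#CC)[C@H]2OC(=O)CC(C)C
F4 | step 13 | C11 methyl carbinol (C11 epimers) | CC1(C)O[C@@H]2[C@H](C(C)O)C[C@@H](O[Si](C)(C)C(C)(C)C)[C@H](C)[C@@]3(COC(c4ccc(OC)cc4)O3)[C@@H]2O1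
F5 | step 13 | C11 methyl ketone | CC1(C)O[C@@H]2[C@H](C(C)=O)C[C@@H](O[Si](C)(C)C(C)(C)C)[C@H](C)[C@@]3(COC(c4ccc(OC)cc4)O3)[C@@H]2O1
F6 | step 13 | C11 enol triflate | CC1(C)O[C@@H]2[C@H](C(=C)OS(=O)(=O)C(F)(F)F)C[C@@H](O[Si](C)(C)C(C)(C)C)[C@H](C)[C@@]3(COC(c4ccc(OC)cc4)O3)[C@@H]2O1
F7 | step 13 | tetraol enol triflate | O[C@@H]1[C@H](C(=C)OS(=O)(=O)C(F)(F)F)C[C@@H](O[Si](C)(C)C(C)(C)C)[C@H](C)[C@@](O)(CO)[C@@H]1O
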